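## The problem

The target is a stilbenoid octaphenol built from six benzene rings. Two trans-2,3-diaryl-2,3-dihydrobenzofurans are joined by a bond from C3 of the upper unit to C6' of the lower unit, and the upper unit carries an (E)-4-hydroxystyryl group on C6 of its benzo ring (ring A). The only rings that have to be made are the two dihydrofurans.

The four stereocentres form two trans pairs, (2R,3R) in the upper ring and (2S,3S) in the lower ring. The pairs have opposite absolute sense and are separated by the meta-substituted benzo ring of the lower unit (ring C), so neither can direct the other and each must be set by a reagent. Within a pair, C3 can control C2, because C2 is a benzylic ether carbon bearing a 4-oxygenated aryl group; it ionises easily and trans is the thermodynamic arrangement.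

The same lability is the main hazard. Strong acid at ambient temperature opens O1–C2, the stilbene adds electrophiles and is reduced under hydrogenation (which would also cleave the benzylic C2–O bonds), and the free polyphenol oxidises readily. The eight hydroxyls therefore have to be unmasked cold and without hydrogen.

The enabling feature is the same in both units. In each dihydrobenzofuran (O1, C2, C3, C3a, C7a) the benzo ring has oxygen on both carbons flanking C3a (O1 on C7a, a hydroxyl on C4), and C2 carries a cation-stabilising 4-oxygenated aryl group. O1–C2 and both stereocentres therefore map onto a flat 1-(2,6-dihydroxyaryl)-1,2-diarylethylene whose dihydroxyaryl ring is symmetric, so the closing hydroxyl needs no differentiation.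

## Retrosynthesis

**26 from 25.** No skeletal bond is cut; the last step removes seven benzyl ethers from 25. Benzyl is preferred to methyl because aryl benzyl ethers fall to BCl3 with pentamethylbenzene at −78 °C, whereas methyl ethers need BBr3 near room temperature, where O1–C2 ionises. Hydrogenolysis is excluded by the stilbene and the benzylic C2–O bonds, and silyl or acyl groups would not survive the organometallic steps. The forward reaction must leave two benzylic ethers and a stilbene intact.

**25 from 23 and 24.** The aryl–vinyl bond between C6 and the stilbene is cut, giving bromide 23 and 4-benzyloxystyrene 24 (Heck reaction). A Wittig-type cut would need a formyl group and more steps. Placing the stilbene after the ring closure keeps it away from the chiral acid, and the bromine is an inert spectator until then.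

**23 from 22 (key disconnection).** O1–C2 and the C3–H bond are cut, leading to the flat triarylethylene diol 22. A ring and two stereocentres are removed in one operation. The neighbouring cut at C2–C3 (benzylic anion onto a diaryl ketone) gives the wrong oxidation level and no handle for asymmetry, and an oxidative stilbene coupling offers no regio- or enantiocontrol. The forward reaction must protonate C3 on one face under catalyst control and close the ring trans.

**22 from 21, 20, 17 and 18.** The ring A hydroxyls of 22 are masked as allyl ethers in 21. The C2=C3 double bond comes from dehydration of tertiary alcohol 20, and the C2–C3 bond from addition of the benzylic Grignard reagent 19 (from chloride 18) to diaryl ketone 17. Allyl is chosen over silyl because an ortho silyloxy group next to a benzylic alkoxide migrates and releases an ortho-quinone methide that adds a second organometallic. Allyl ethers are inert there and leave under neutral zerovalent-palladium conditions that cannot trigger a racemic cyclisation. Ketone 17 has no α-hydrogen, so it is preferred to the isomeric deoxybenzoin, which would enolise.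

**17 from 16, 14 and 3.** The C3–C6' bond is cut: aryllithium 15, made from bromide 14, adds to aldehyde 3 to give carbinol 16, which is oxidised to 17. The precursors are a complete lower unit and a one-ring aldehyde. Bromine–lithium exchange must outrun deprotonation of 14.

**14 from 13 and 12.** The lower ring is opened by the same cut, O1'–C2', to triarylethylene diol 12; phenol 13 is then benzylated to 14. Using the reaction twice means one method serves both rings and is first tested on the simpler substrate. Because the lower ring has the opposite absolute sense, the mirror-image acid is used.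

**12 from 11, 10, 7, 8, 6, 4 and 3.** The same assembly applies: deallylation of 11, dehydration of 10, addition of Grignard reagent 9 (from chloride 8) to ketone 7, oxidation of carbinol 6, and addition of aryllithium 5 (from bromide 4) to aldehyde 3.

**3 from 2 and 1.** Aldehyde 3 supplies ring A, ring C and the future C3 and C3' carbons; it is used twice. It comes from commercial 1 by cleavage of the two chelated methyl ethers to 2 and allylation.

## Roads not taken

Alternative 1: The lower ring is traced to the six-membered lactone A1. An isothiourea catalyst (HyperBTM) turns an arylacetic ester into an ammonium enolate, which adds to the ortho-quinone methide of ring C released by base from a sulfone. This forms the future C2'–C3' bond, and lactonisation gives A1 with both stereocentres set. The reaction class is known and reliably trans- and enantioselective, so in precedent this road is clearly stronger than the chosen one. Its weak point is the extra carbon. The lactone carbonyl must be excised and O1'–C2' made afterwards, through ring opening, oxidative decarboxylation to a C2' cation and reclosure, which costs several steps. The quinone methide is also flanked by a methoxy group and an aryl group, and the road solves only the lower ring. The chosen plan sets against this a precursor with no carbon to remove, one method for both rings, and the free C4 hydroxyl as a direct outcome. If step 8 failed, a lactone of this kind would be the natural source of a building block like 14.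

Alternative 2: The lower ring is cut back to the flavanone hesperetin A2. After O-alkylation, PhI(OAc)2 (trivalent iodine) with H2SO4 in trimethyl orthoformate induces a 1,2-shift of the ring C carbon from C4 to C3. The pyranone contracts to the dihydrofuran ester A3, with C2' taken from the chiral pool and the ester trans to the aryl group. Cheap chirality without a catalyst and a known key step are real advantages over the chosen plan. For this target, however, C3' ends with an ester where the 3,5-dihydroxyphenyl ring must stand, so an arene must be built or coupled there and C3' re-set. C6' carries oxygen where a carbon bond is needed. The flavanone stereocentre can racemise through the chalcone under the acid or during alkylation. The 4-methoxy group of A2 forces a late methyl ether cleavage that the dihydrobenzofurans tolerate poorly. The chosen plan brings every aryl ring in at the right position and oxidation level, at the price of an unproven asymmetric step.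

Alternative 3: Ring C is grown on a 2-diazocyclohexane-1,3-dione that already carries the upper unit. The appropriate enantiomer of Rh2(PTTL)4 (divalent rhodium) forms a carbene that a stilbene attacks through its 3,5-dimethoxyphenyl-bearing carbon (C3'–C3a'); the enolate oxygen then closes on the benzylic cation (O1'–C2') to give A4, which must afterwards be dehydrogenated to the phenol of ring C. This is more convergent than the chosen plan, since it joins the halves while making the ring. The weak points are several. The orientation on a stilbene with two similarly electron-rich aryl groups is uncertain, and asymmetric induction with acceptor/acceptor carbenes and 1,2-diaryl alkenes has little precedent. Aromatisation of A4 must be done next to two benzylic ethers. The upper ring must already exist as a single enantiomer, so a second asymmetric method is still required. The chosen plan keeps all rings aromatic throughout and needs one method only.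

Key step: step 15

Remark on geometry: the triarylethylenes 11, 12, 21 and 22 are drawn as Z isomers (2,6-dioxygenated ring cis to the benzylidene aryl group), the geometry expected from elimination through the twisted diarylmethyl cation; the E isomers would serve equally, since reversible protonation at C2 under the acid can interconvert them.

Remark on the catalyst: the sense of induction of the imidodiphosphorimidate (IDPi) acid HN[P(=NTf)(O2C20H10Ar2)]2 (3,3'-diaryl-1,1'-binaphthalene-2,2'-diolate backbone, Ar = 3,5-(CF3)2C6H3) cannot be predicted; it is to be established in step 8, where whichever enantiomer delivers the (2S,3S) ring is taken, and its mirror image then serves for the (2R,3R) ring.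

Step 1
Reactants: 1 4-bromo-2,6-dimethoxybenzaldehyde
Product: 2 4-bromo-2,6-dihydroxybenzaldehyde
Conditions: AlCl3 (3 equiv), CH2Cl2, 0 °C to rt; aq HCl
Reagents that add atoms: none
Why: Lewis-acid ether cleavage; AlCl3 chelates between the formyl oxygen and each ortho methoxy group, which activates exactly these two methyl ethers for attack by chloride, and the aryl bromide and aldehyde are untouched.

Step 2
Reactants: 2 4-bromo-2,6-dihydroxybenzaldehyde
Product: 3 4-bromo-2,6-bis(allyloxy)benzaldehyde
Conditions: allyl bromide, K2CO3, DMF, 50 °C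
Reagents that add atoms: allyl bromide, C=CCBr
Why: Williamson etherification of both phenols; allyl is chosen because it does not migrate to a neighbouring alkoxide during the organometallic steps and leaves later under neutral conditions.

Step 3
Reactants: 4 1-bromo-3,5-bis(benzyloxy)benzene; 3 4-bromo-2,6-bis(allyloxy)benzaldehyde
Product: 6 [4-bromo-2,6-bis(allyloxy)phenyl][3,5-bis(benzyloxy)phenyl]methanol (racemic), via 3,5-bis(benzyloxy)phenyllithium 5 (not isolated)
Conditions: n-BuLi, THF, −78 °C; then 3, −78 °C; H2O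
Reagents that add atoms: none
Why: Bromine–lithium exchange on 4 is fast at −78 °C and the aryllithium adds to the formyl group of 3 faster than it exchanges with the aryl bromide of 3; the racemic carbinol centre is removed in step 4.

Step 4
Reactants: 6 [4-bromo-2,6-bis(allyloxy)phenyl][3,5-bis(benzyloxy)phenyl]methanol
Product: 7 [4-bromo-2,6-bis(allyloxy)phenyl][3,5-bis(benzyloxy)phenyl]methanone
Conditions: Dess–Martin periodinane, CH2Cl2, rt
Reagents that add atoms: none
Why: Dess–Martin oxidation of a secondary diaryl carbinol; the neutral conditions spare the allyl and benzyl ethers and the aryl bromide.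

Step 5
Reactants: 7 [4-bromo-2,6-bis(allyloxy)phenyl][3,5-bis(benzyloxy)phenyl]methanone; 8 3,4-bis(benzyloxy)benzyl chloride
Product: 10 1-[4-bromo-2,6-bis(allyloxy)phenyl]-1-[3,5-bis(benzyloxy)phenyl]-2-[3,4-bis(benzyloxy)phenyl]ethan-1-ol (racemic), via 3,4-bis(benzyloxy)benzylmagnesium chloride 9 (not isolated)
Conditions: 8, Mg, THF, 0 °C; then 7, 0 °C to rt; H2O
Reagents that add atoms: none
Why: Grignard addition to a diaryl ketone that has no α-hydrogen, so 1,2-addition is the only productive path; the benzylic Grignard reagent is formed cold and dilute to limit Wurtz coupling, and the racemic carbinol centre disappears in step 6.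

Step 6
Reactants: 10 1-[4-bromo-2,6-bis(allyloxy)phenyl]-1-[3,5-bis(benzyloxy)phenyl]-2-[3,4-bis(benzyloxy)phenyl]ethan-1-ol
Product: 11 1,3-bis(allyloxy)-5-bromo-2-{(Z)-1-[3,5-bis(benzyloxy)phenyl]-2-[3,4-bis(benzyloxy)phenyl]ethenyl}benzene
Conditions: MsCl, Et3N, CH2Cl2, 0 °C to rt
Reagents that add atoms: none
Why: Mesylation through sulfene and E1 elimination of the doubly benzylic tertiary mesylate under amine buffering; the proton should be lost from the rotamer that places the benzylic aryl group beside the twisted 2,6-dioxygenated ring, so the Z alkene with the two conjugating aryl groups trans is expected.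

Step 7
Reactants: 11 1,3-bis(allyloxy)-5-bromo-2-{(Z)-1-[3,5-bis(benzyloxy)phenyl]-2-[3,4-bis(benzyloxy)phenyl]ethenyl}benzene
Product: 12 5-bromo-2-{(Z)-1-[3,5-bis(benzyloxy)phenyl]-2-[3,4-bis(benzyloxy)phenyl]ethenyl}benzene-1,3-diol
Conditions: Pd(PPh3)4 (5 mol%), morpholine, THF, rt
Reagents that add atoms: none
Why: Tsuji–Trost-type deallylation; zerovalent palladium ionises the aryl allyl ethers to π-allyl complexes that morpholine traps, which at room temperature is much faster than oxidative addition into the aryl bromide, and no acid touches the alkene.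

Step 8
Reactants: 12 5-bromo-2-{(Z)-1-[3,5-bis(benzyloxy)phenyl]-2-[3,4-bis(benzyloxy)phenyl]ethenyl}benzene-1,3-diol
Product: 13 (2S,3S)-2-[3,4-bis(benzyloxy)phenyl]-3-[3,5-bis(benzyloxy)phenyl]-6-bromo-2,3-dihydro-1-benzofuran-4-ol
Conditions: IDPi acid HN[P(=NTf)(O2C20H10Ar2)]2 (Ar = 3,5-(CF3)2C6H3, 5 mol%, enantiomer giving the 2S,3S ring), CHCl3 (0.01 M), 0 °C to rt
Reagents that add atoms: none
Why: Proposed new method: the chiral acid should protonate the stilbene-like alkene at C3 (the dihydroxyaryl ring is twisted out of conjugation, so the charge goes to the 3,4-bis(benzyloxy)benzylic carbon C2), and a hydroxyl held over the face of C2 closes O1–C2 in a stepwise 5-endo closure. The face of protonation sets C3 under catalyst control and C2 follows as the trans isomer; the closest known reaction type is the IDPi-catalysed asymmetric intramolecular hydroalkoxylation of alkenols.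

Step 9
Reactants: 13 (2S,3S)-2-[3,4-bis(benzyloxy)phenyl]-3-[3,5-bis(benzyloxy)phenyl]-6-bromo-2,3-dihydro-1-benzofuran-4-ol
Product: 14 (2S,3S)-4-(benzyloxy)-2-[3,4-bis(benzyloxy)phenyl]-3-[3,5-bis(benzyloxy)phenyl]-6-bromo-2,3-dihydro-1-benzofuran
Conditions: BnBr, K2CO3, DMF, rt
Reagents that add atoms: benzyl bromide, BrCc1ccccc1
Why: Williamson benzylation of the remaining phenol; neither stereocentre is acidic under carbonate and the C2 aryl group has no free para hydroxyl that could open the ring.

Step 10
Reactants: 14 (2S,3S)-4-(benzyloxy)-2-[3,4-bis(benzyloxy)phenyl]-3-[3,5-bis(benzyloxy)phenyl]-6-bromo-2,3-dihydro-1-benzofuran; 3 4-bromo-2,6-bis(allyloxy)benzaldehyde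
Product: 16 [(2S,3S)-4-(benzyloxy)-2-[3,4-bis(benzyloxy)phenyl]-3-[3,5-bis(benzyloxy)phenyl]-2,3-dihydro-1-benzofuran-6-yl][4-bromo-2,6-bis(allyloxy)phenyl]methanol (both carbinol epimers), via dihydrobenzofuran-6-yllithium 15 (not isolated)
Conditions: n-BuLi, THF, −78 °C; then 3, −78 °C; H2O
Reagents that add atoms: none
Why: Bromine–lithium exchange at −78 °C outruns deprotonation at C3 or at the benzylic ether carbons, and the aryllithium adds to the aldehyde; the carbinol epimers are of no consequence because step 11 removes the centre.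

Step 11
Reactants: 16 [(2S,3S)-4-(benzyloxy)-2-[3,4-bis(benzyloxy)phenyl]-3-[3,5-bis(benzyloxy)phenyl]-2,3-dihydro-1-benzofuran-6-yl][4-bromo-2,6-bis(allyloxy)phenyl]methanol
Product: 17 [(2S,3S)-4-(benzyloxy)-2-[3,4-bis(benzyloxy)phenyl]-3-[3,5-bis(benzyloxy)phenyl]-2,3-dihydro-1-benzofuran-6-yl][4-bromo-2,6-bis(allyloxy)phenyl]methanone
Conditions: Dess–Martin periodinane, CH2Cl2, rt
Reagents that add atoms: none
Why: Dess–Martin oxidation of a secondary diaryl carbinol; the acetic acid released is too weak to ionise the benzylic ether of the dihydrobenzofuran.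

Step 12
Reactants: 17 [(2S,3S)-4-(benzyloxy)-2-[3,4-bis(benzyloxy)phenyl]-3-[3,5-bis(benzyloxy)phenyl]-2,3-dihydro-1-benzofuran-6-yl][4-bromo-2,6-bis(allyloxy)phenyl]methanone; 18 4-(benzyloxy)benzyl chloride
Product: 20 1-[(2S,3S)-4-(benzyloxy)-2-[3,4-bis(benzyloxy)phenyl]-3-[3,5-bis(benzyloxy)phenyl]-2,3-dihydro-1-benzofuran-6-yl]-1-[4-bromo-2,6-bis(allyloxy)phenyl]-2-[4-(benzyloxy)phenyl]ethan-1-ol (both carbinol epimers), via 4-(benzyloxy)benzylmagnesium chloride 19 (not isolated)
Conditions: 18, Mg, THF, 0 °C; then 17, 0 °C to rt; H2O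
Reagents that add atoms: none
Why: Grignard addition to a non-enolisable diaryl ketone, as in step 5; the new carbinol centre is removed in step 13.

Step 13
Reactants: 20 1-[(2S,3S)-4-(benzyloxy)-2-[3,4-bis(benzyloxy)phenyl]-3-[3,5-bis(benzyloxy)phenyl]-2,3-dihydro-1-benzofuran-6-yl]-1-[4-bromo-2,6-bis(allyloxy)phenyl]-2-[4-(benzyloxy)phenyl]ethan-1-ol
Product: 21 (2S,3S)-4-(benzyloxy)-2-[3,4-bis(benzyloxy)phenyl]-3-[3,5-bis(benzyloxy)phenyl]-6-{(Z)-2-[4-(benzyloxy)phenyl]-1-[4-bromo-2,6-bis(allyloxy)phenyl]ethenyl}-2,3-dihydro-1-benzofuran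
Conditions: MsCl, Et3N, CH2Cl2, 0 °C to rt
Reagents that add atoms: none
Why: Mesylation and E1 elimination as in step 6; the amine-buffered medium spares the O1'–C2' benzylic ether of the lower ring, and the Z alkene is expected for the same conformational reason.

Step 14
Reactants: 21 (2S,3S)-4-(benzyloxy)-2-[3,4-bis(benzyloxy)phenyl]-3-[3,5-bis(benzyloxy)phenyl]-6-{(Z)-2-[4-(benzyloxy)phenyl]-1-[4-bromo-2,6-bis(allyloxy)phenyl]ethenyl}-2,3-dihydro-1-benzofuran
Product: 22 5-bromo-2-{(Z)-1-[(2S,3S)-4-(benzyloxy)-2-[3,4-bis(benzyloxy)phenyl]-3-[3,5-bis(benzyloxy)phenyl]-2,3-dihydro-1-benzofuran-6-yl]-2-[4-(benzyloxy)phenyl]ethenyl}benzene-1,3-diol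
Conditions: Pd(PPh3)4 (5 mol%), morpholine, THF, rt
Reagents that add atoms: none
Why: Tsuji–Trost-type deallylation as in step 7; the neutral conditions free both hydroxyls of ring A without any acid that could start a racemic ring closure.

Step 15
Reactants: 22 5-bromo-2-{(Z)-1-[(2S,3S)-4-(benzyloxy)-2-[3,4-bis(benzyloxy)phenyl]-3-[3,5-bis(benzyloxy)phenyl]-2,3-dihydro-1-benzofuran-6-yl]-2-[4-(benzyloxy)phenyl]ethenyl}benzene-1,3-diol
Product: 23 (2R,3R)-3-[(2S,3S)-4-(benzyloxy)-2-[3,4-bis(benzyloxy)phenyl]-3-[3,5-bis(benzyloxy)phenyl]-2,3-dihydro-1-benzofuran-6-yl]-2-[4-(benzyloxy)phenyl]-6-bromo-2,3-dihydro-1-benzofuran-4-ol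
Conditions: IDPi acid HN[P(=NTf)(O2C20H10Ar2)]2 (Ar = 3,5-(CF3)2C6H3, 5 mol%, enantiomer giving the 2R,3R ring), CHCl3 (0.01 M), 0 °C to rt
Reagents that add atoms: none
Why: Proposed new method: the confined acid should transfer its proton to C3, the alkene carbon bearing ring A and the dihydrobenzofuranyl ring, so that the charge develops at C2, where the coplanar 4-benzyloxyphenyl ring stabilises it in a contact ion pair with the chiral anion. Ring A stands perpendicular to the alkene, which both withholds its stabilisation from a C3 cation and places a hydroxyl above and below C2, so one of them closes O1–C2; the closure is formally 5-endo-trig but is allowed because it runs stepwise through the benzylic cation, and since ring A is symmetric the two hydroxyls are equivalent once C3 is tetrahedral. The closest known reaction type is the IDPi-catalysed asymmetric intramolecular hydroalkoxylation of alkenols; what is new is capture at the less substituted carbon of a triarylethylene by a phenol in a five-membered endo mode. C3 is set by the face of proton transfer inside the catalyst pocket, with the mirror image of the step 8 acid because the upper ring has the opposite absolute sense to the lower one, whose centres lie across ring C and should exert little influence. C2 follows C3: the cation is captured with the two aryl groups anti, and any cis isomer can equilibrate to trans through reversible ionisation of O1–C2 under the same acid. The selectivity needed is protonation at C3 rather than C2; protonation at C2 gives a diarylmethyl cation of ortho-quinone methide type that has no nucleophile within reach (oxygen attack would make a four-membered ring) and should revert, at most interconverting the alkene geometries. High dilution in a non-nucleophilic solvent is meant to suppress intermolecular Friedel–Crafts capture of that cation, and the aryl bromide, benzyl ethers and existing dihydrobenzofuran should be inert to a catalytic acid at this temperature.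

Step 16
Reactants: 23 (2R,3R)-3-[(2S,3S)-4-(benzyloxy)-2-[3,4-bis(benzyloxy)phenyl]-3-[3,5-bis(benzyloxy)phenyl]-2,3-dihydro-1-benzofuran-6-yl]-2-[4-(benzyloxy)phenyl]-6-bromo-2,3-dihydro-1-benzofuran-4-ol; 24 4-benzyloxystyrene
Product: 25 (2R,3R)-3-[(2S,3S)-4-(benzyloxy)-2-[3,4-bis(benzyloxy)phenyl]-3-[3,5-bis(benzyloxy)phenyl]-2,3-dihydro-1-benzofuran-6-yl]-2-[4-(benzyloxy)phenyl]-6-{(E)-2-[4-(benzyloxy)phenyl]ethenyl}-2,3-dihydro-1-benzofuran-4-ol
Conditions: Pd(OAc)2 (5 mol%), P(o-tol)3, Et3N, DMF, 90 °C
Reagents that add atoms: none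
Why: Mizoroki–Heck reaction; oxidative addition into the aryl bromide, insertion of the styrene at its terminal carbon and syn β-hydride elimination give the E stilbene, and the free phenol and the four stereocentres are untouched by triethylamine at this temperature.

Step 17
Reactants: 25 (2R,3R)-3-[(2S,3S)-4-(benzyloxy)-2-[3,4-bis(benzyloxy)phenyl]-3-[3,5-bis(benzyloxy)phenyl]-2,3-dihydro-1-benzofuran-6-yl]-2-[4-(benzyloxy)phenyl]-6-{(E)-2-[4-(benzyloxy)phenyl]ethenyl}-2,3-dihydro-1-benzofuran-4-ol
Product: 26 (2R,3R)-3-[(2S,3S)-2-(3,4-dihydroxyphenyl)-3-(3,5-dihydroxyphenyl)-4-hydroxy-2,3-dihydro-1-benzofuran-6-yl]-2-(4-hydroxyphenyl)-6-[(E)-2-(4-hydroxyphenyl)ethenyl]-2,3-dihydro-1-benzofuran-4-ol (CNP0107857.3)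
Conditions: BCl3, pentamethylbenzene, CH2Cl2, −78 °C; then MeOH
Reagents that add atoms: none
Why: Lewis-acid debenzylation with a non-basic cation scavenger; BCl3 cleaves the seven aryl benzyl ethers at −78 °C and pentamethylbenzene takes up the benzyl cations, so no hydrogen is needed and the stilbene and electron-rich rings are not benzylated. At this temperature the O1–C2 ethers are expected to stay closed, as is known for polybenzylated stilbenoid dihydrobenzofurans.

Compound list

1 | 4-bromo-2,6-dimethoxybenzaldehyde | COc1cc(Br)cc(OC)c1C=O | starting material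
2 | 4-bromo-2,6-dihydroxybenzaldehyde | Oc1cc(Br)cc(O)c1C=O | intermediate
3 | 4-bromo-2,6-bis(allyloxy)benzaldehyde | C=CCOc1cc(Br)cc(OCC=C)c1C=O | intermediate
4 | 1-bromo-3,5-bis(benzyloxy)benzene | Brc1cc(OCc2ccccc2)cc(OCc2ccccc2)c1 | starting material
5 | 3,5-bis(benzyloxy)phenyllithium | [Li]c1cc(OCc2ccccc2)cc(OCc2ccccc2)c1 | intermediate
6 | [4-bromo-2,6-bis(allyloxy)phenyl][3,5-bis(benzyloxy)phenyl]methanol (racemic) | C=CCOc1cc(Br)cc(OCC=C)c1C(O)c1cc(OCc2ccccc2)cc(OCc2ccccc2)c1 | intermediate
7 | [4-bromo-2,6-bis(allyloxy)phenyl][3,5-bis(benzyloxy)phenyl]methanone | C=CCOc1cc(Br)cc(OCC=C)c1C(=O)c1cc(OCc2ccccc2)cc(OCc2ccccc2)c1 | intermediate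
8 | 3,4-bis(benzyloxy)benzyl chloride | ClCc1ccc(OCc2ccccc2)c(OCc2ccccc2)c1 | starting material
9 | 3,4-bis(benzyloxy)benzylmagnesium chloride | Cl[Mg]Cc1ccc(OCc2ccccc2)c(OCc2ccccc2)c1 | intermediate
10 | 1-[4-bromo-2,6-bis(allyloxy)phenyl]-1-[3,5-bis(benzyloxy)phenyl]-2-[3,4-bis(benzyloxy)phenyl]ethan-1-ol (racemic) | C=CCOc1cc(Br)cc(OCC=C)c1C(O)(Cc1ccc(OCc2ccccc2)c(OCc2ccccc2)c1)c1cc(OCc2ccccc2)cc(OCc2ccccc2)c1 | intermediate
11 | 1,3-bis(allyloxy)-5-bromo-2-{(Z)-1-[3,5-bis(benzyloxy)phenyl]-2-[3,4-bis(benzyloxy)phenyl]ethenyl}benzene | C=CCOc1cc(Br)cc(OCC=C)c1/C(=C\c1ccc(OCc2ccccc2)c(OCc2ccccc2)c1)c1cc(OCc2ccccc2)cc(OCc2ccccc2)c1 | intermediate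
12 | 5-bromo-2-{(Z)-1-[3,5-bis(benzyloxy)phenyl]-2-[3,4-bis(benzyloxy)phenyl]ethenyl}benzene-1,3-diol | Oc1cc(Br)cc(O)c1/C(=C\c1ccc(OCc2ccccc2)c(OCc2ccccc2)c1)c1cc(OCc2ccccc2)cc(OCc2ccccc2)c1 | intermediate
13 | (2S,3S)-2-[3,4-bis(benzyloxy)phenyl]-3-[3,5-bis(benzyloxy)phenyl]-6-bromo-2,3-dihydro-1-benzofuran-4-ol | Brc1cc(O)c2c(c1)O[C@H](c1ccc(OCc3ccccc3)c(OCc3ccccc3)c1)[C@H]2c1cc(OCc2ccccc2)cc(OCc2ccccc2)c1 | intermediate
14 | (2S,3S)-4-(benzyloxy)-2-[3,4-bis(benzyloxy)phenyl]-3-[3,5-bis(benzyloxy)phenyl]-6-bromo-2,3-dihydro-1-benzofuran | Brc1cc(OCc3ccccc3)c2c(c1)O[C@H](c1ccc(OCc3ccccc3)c(OCc3ccccc3)c1)[C@H]2c1cc(OCc2ccccc2)cc(OCc2ccccc2)c1 | intermediate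
15 | [(2S,3S)-4-(benzyloxy)-2-[3,4-bis(benzyloxy)phenyl]-3-[3,5-bis(benzyloxy)phenyl]-2,3-dihydro-1-benzofuran-6-yl]lithium | [Li]c1cc(OCc3ccccc3)c2c(c1)O[C@H](c1ccc(OCc3ccccc3)c(OCc3ccccc3)c1)[C@H]2c1cc(OCc2ccccc2)cc(OCc2ccccc2)c1 | intermediate
16 | [(2S,3S)-4-(benzyloxy)-2-[3,4-bis(benzyloxy)phenyl]-3-[3,5-bis(benzyloxy)phenyl]-2,3-dihydro-1-benzofuran-6-yl][4-bromo-2,6-bis(allyloxy)phenyl]methanol (both carbinol epimers) | C=CCOc1cc(Br)cc(OCC=C)c1C(O)c1cc(OCc3ccccc3)c2c(c1)O[C@H](c1ccc(OCc3ccccc3)c(OCc3ccccc3)c1)[C@H]2c1cc(OCc2ccccc2)cc(OCc2ccccc2)c1 | intermediate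
17 | [(2S,3S)-4-(benzyloxy)-2-[3,4-bis(benzyloxy)phenyl]-3-[3,5-bis(benzyloxy)phenyl]-2,3-dihydro-1-benzofuran-6-yl][4-bromo-2,6-bis(allyloxy)phenyl]methanone | C=CCOc1cc(Br)cc(OCC=C)c1C(=O)c1cc(OCc3ccccc3)c2c(c1)O[C@H](c1ccc(OCc3ccccc3)c(OCc3ccccc3)c1)[C@H]2c1cc(OCc2ccccc2)cc(OCc2ccccc2)c1 | intermediate
18 | 4-(benzyloxy)benzyl chloride | ClCc1ccc(OCc2ccccc2)cc1 | starting material
19 | 4-(benzyloxy)benzylmagnesium chloride | Cl[Mg]Cc1ccc(OCc2ccccc2)cc1 | intermediate
20 | 1-[(2S,3S)-4-(benzyloxy)-2-[3,4-bis(benzyloxy)phenyl]-3-[3,5-bis(benzyloxy)phenyl]-2,3-dihydro-1-benzofuran-6-yl]-1-[4-bromo-2,6-bis(allyloxy)phenyl]-2-[4-(benzyloxy)phenyl]ethan-1-ol (both carbinol epimers) | C=CCOc1cc(Br)cc(OCC=C)c1C(O)(Cc1ccc(OCc2ccccc2)cc1)c1cc(OCc3ccccc3)c2c(c1)O[C@H](c1ccc(OCc3ccccc3)c(OCc3ccccc3)c1)[C@H]2c1cc(OCc2ccccc2)cc(OCc2ccccc2)c1 | intermediate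
21 | (2S,3S)-4-(benzyloxy)-2-[3,4-bis(benzyloxy)phenyl]-3-[3,5-bis(benzyloxy)phenyl]-6-{(Z)-2-[4-(benzyloxy)phenyl]-1-[4-bromo-2,6-bis(allyloxy)phenyl]ethenyl}-2,3-dihydro-1-benzofuran | C=CCOc1cc(Br)cc(OCC=C)c1/C(=C\c1ccc(OCc2ccccc2)cc1)c1cc(OCc3ccccc3)c2c(c1)O[C@H](c1ccc(OCc3ccccc3)c(OCc3ccccc3)c1)[C@H]2c1cc(OCc2ccccc2)cc(OCc2ccccc2)c1 | intermediate
22 | 5-bromo-2-{(Z)-1-[(2S,3S)-4-(benzyloxy)-2-[3,4-bis(benzyloxy)phenyl]-3-[3,5-bis(benzyloxy)phenyl]-2,3-dihydro-1-benzofuran-6-yl]-2-[4-(benzyloxy)phenyl]ethenyl}benzene-1,3-diol | Oc1cc(Br)cc(O)c1/C(=C\c1ccc(OCc2ccccc2)cc1)c1cc(OCc3ccccc3)c2c(c1)O[C@H](c1ccc(OCc3ccccc3)c(OCc3ccccc3)c1)[C@H]2c1cc(OCc2ccccc2)cc(OCc2ccccc2)c1 | intermediate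
23 | (2R,3R)-3-[(2S,3S)-4-(benzyloxy)-2-[3,4-bis(benzyloxy)phenyl]-3-[3,5-bis(benzyloxy)phenyl]-2,3-dihydro-1-benzofuran-6-yl]-2-[4-(benzyloxy)phenyl]-6-bromo-2,3-dihydro-1-benzofuran-4-ol | Brc1cc(O)c2c(c1)O[C@@H](c1ccc(OCc3ccccc3)cc1)[C@@H]2c1cc(OCc3ccccc3)c2c(c1)O[C@H](c1ccc(OCc3ccccc3)c(OCc3ccccc3)c1)[C@H]2c1cc(OCc2ccccc2)cc(OCc2ccccc2)c1 | intermediate
24 | 4-benzyloxystyrene | C=Cc1ccc(OCc2ccccc2)cc1 | starting material
25 | (2R,3R)-3-[(2S,3S)-4-(benzyloxy)-2-[3,4-bis(benzyloxy)phenyl]-3-[3,5-bis(benzyloxy)phenyl]-2,3-dihydro-1-benzofuran-6-yl]-2-[4-(benzyloxy)phenyl]-6-{(E)-2-[4-(benzyloxy)phenyl]ethenyl}-2,3-dihydro-1-benzofuran-4-ol | c1ccccc1COc1ccc(/C=C/c2cc(O)c3c(c2)O[C@@H](c2ccc(OCc4ccccc4)cc2)[C@@H]3c2cc(OCc4ccccc4)c3c(c2)O[C@H](c2ccc(OCc4ccccc4)c(OCc4ccccc4)c2)[C@H]3c2cc(OCc3ccccc3)cc(OCc3ccccc3)c2)cc1 | intermediate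
26 | (2R,3R)-3-[(2S,3S)-2-(3,4-dihydroxyphenyl)-3-(3,5-dihydroxyphenyl)-4-hydroxy-2,3-dihydro-1-benzofuran-6-yl]-2-(4-hydroxyphenyl)-6-[(E)-2-(4-hydroxyphenyl)ethenyl]-2,3-dihydro-1-benzofuran-4-ol | Oc1ccc(/C=C/c2cc(O)c3c(c2)O[C@@H](c2ccc(O)cc2)[C@@H]3c2cc(O)c3c(c2)O[C@H](c2ccc(O)c(O)c2)[C@H]3c2cc(O)cc(O)c2)cc1 | target

Total step count: 17. Longest linear sequence: 17 steps (1 to 26); 4, 8, 18 and 24 are purchased and enter without steps of their own.

Least certain steps

**Step 15 (key step, proposed new method).** The most likely failure is that proton transfer to C3 does not compete. The substrate may then shuttle through the C2-protonated cation and be slowly consumed by intermolecular Friedel–Crafts alkylation of another resorcinol ring. Alternatively the ring may close without useful facial discrimination, because the substrate is large for the catalyst pocket.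

Fallback by known chemistry, from 22 back to 23:
- Hydroboration of 22 with BH3·THF in excess (the phenols become aryloxyboranes that deliver boron to C2), then oxidation with NaBO3·4H2O, should give by syn addition the hydroxyethyl triol F1 as two diastereomers at the new centres.
- Intramolecular Mitsunobu etherification (PPh3, DIAD, THF) closes O1–C2 with inversion, which from the syn adduct of the Z alkene gives the trans ring.
- 23 is then separated by chromatography from its upper-ring (2S,3S) diastereomer F2.

**Step 8 (proposed new method).** The likely failure is poor facial selectivity of protonation, or the same diversion to intermolecular alkylation, on the first and simpler substrate.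

Fallback by known chemistry, from 12 back to 13:
- Hydroboration–oxidation of 12 (BH3·THF, then NaBO3·4H2O) should give the racemic hydroxyethyl triol F3.
- Mitsunobu closure (PPh3, DIAD, THF) gives the racemic trans phenol.
- This is resolved by preparative chromatography on a chiral stationary phase into 13 and its (2R,3R) enantiomer F4.

**Steps 12 and 5.** Addition of a benzylic Grignard reagent to a diaryl ketone with two ortho alkoxy groups may be slow. Wurtz coupling during formation of the reagent and electron-transfer reduction of the ketone would then dominate.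

Fallback, from 3 back to 20 (the same applies to 7 and 10 with reagent 9):
- The order of bond formation is reversed. Grignard reagent 19 adds to the unhindered aldehyde 3 to give the secondary benzyl carbinol F5, and Dess–Martin oxidation gives the aryl benzyl ketone F6.
- The organocerium reagent made from aryllithium 15 and CeCl3 (THF, −78 °C) then adds to F6 without enolising it and gives 20.

**Step 17.** During the Lewis-acid step the stilbene may be protonated or benzylated, or attacked by a neighbouring electron-rich ring, and the O1–C2 ethers may ionise if the temperature rises.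

Fallback, from 23 back to 26, moves the Lewis acid ahead of the stilbene and ends with base only:
- 23 is debenzylated (BCl3, pentamethylbenzene, CH2Cl2, −78 °C) to the bromo heptaphenol F7 and acetylated (Ac2O, pyridine) to the bromo heptaacetate F8.
- A Heck reaction with commercial 4-acetoxystyrene (Pd(OAc)2, P(o-tol)3, Et3N, DMF, 90 °C) gives the stilbene octaacetate F9.
- Methanolysis (K2CO3, MeOH, 0 °C, under argon) releases 26.

Further compounds

F1 | step 15 | 5-bromo-2-{(1R,2S)-1-[(2S,3S)-4-(benzyloxy)-2-[3,4-bis(benzyloxy)phenyl]-3-[3,5-bis(benzyloxy)phenyl]-2,3-dihydro-1-benzofuran-6-yl]-2-[4-(benzyloxy)phenyl]-2-hydroxyethyl}benzene-1,3-diol (drawn isomer leads to 23; formed with its (1S,2R) diastereomer) | Oc1cc(Br)cc(O)c1[C@@H](c1cc(OCc2ccccc2)c2c(c1)O[C@H](c1ccc(OCc3ccccc3)c(OCc3ccccc3)c1)[C@H]2c1cc(OCc2ccccc2)cc(OCc2ccccc2)c1)[C@H](O)c1ccc(OCc2ccccc2)cc1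
F2 | step 15 | (2S,3S)-3-[(2S,3S)-4-(benzyloxy)-2-[3,4-bis(benzyloxy)phenyl]-3-[3,5-bis(benzyloxy)phenyl]-2,3-dihydro-1-benzofuran-6-yl]-2-[4-(benzyloxy)phenyl]-6-bromo-2,3-dihydro-1-benzofuran-4-ol | Brc1cc(O)c2c(c1)O[C@H](c1ccc(OCc3ccccc3)cc1)[C@H]2c1cc(OCc3ccccc3)c2c(c1)O[C@H](c1ccc(OCc3ccccc3)c(OCc3ccccc3)c1)[C@H]2c1cc(OCc2ccccc2)cc(OCc2ccccc2)c1
F3 | step 8 | 5-bromo-2-{(1S*,2R*)-1-[3,5-bis(benzyloxy)phenyl]-2-[3,4-bis(benzyloxy)phenyl]-2-hydroxyethyl}benzene-1,3-diol (racemic; one enantiomer drawn) | Oc1cc(Br)cc(O)c1[C@H](c1cc(OCc2ccccc2)cc(OCc2ccccc2)c1)[C@@H](O)c1ccc(OCc2ccccc2)c(OCc2ccccc2)c1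
F4 | step 8 | (2R,3R)-2-[3,4-bis(benzyloxy)phenyl]-3-[3,5-bis(benzyloxy)phenyl]-6-bromo-2,3-dihydro-1-benzofuran-4-ol | Brc1cc(O)c2c(c1)O[C@@H](c1ccc(OCc3ccccc3)c(OCc3ccccc3)c1)[C@@H]2c1cc(OCc2ccccc2)cc(OCc2ccccc2)c1
F5 | step 12 | 1-[4-bromo-2,6-bis(allyloxy)phenyl]-2-[4-(benzyloxy)phenyl]ethan-1-ol (racemic) | C=CCOc1cc(Br)cc(OCC=C)c1C(O)Cc1ccc(OCc2ccccc2)cc1
F6 | step 12 | 1-[4-bromo-2,6-bis(allyloxy)phenyl]-2-[4-(benzyloxy)phenyl]ethan-1-one | C=CCOc1cc(Br)cc(OCC=C)c1C(=O)Cc1ccc(OCc2ccccc2)cc1
F7 | step 17 | (2R,3R)-6-bromo-3-[(2S,3S)-2-(3,4-dihydroxyphenyl)-3-(3,5-dihydroxyphenyl)-4-hydroxy-2,3-dihydro-1-benzofuran-6-yl]-2-(4-hydroxyphenyl)-2,3-dihydro-1-benzofuran-4-ol | Brc1cc(O)c2c(c1)O[C@@H](c1ccc(O)cc1)[C@@H]2c1cc(O)c2c(c1)O[C@H](c1ccc(O)c(O)c1)[C@H]2c1cc(O)cc(O)c1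
F8 | step 17 | heptaacetate of F7 | Brc1cc(OC(C)=O)c2c(c1)O[C@@H](c1ccc(OC(C)=O)cc1)[C@@H]2c1cc(OC(C)=O)c2c(c1)O[C@H](c1ccc(OC(C)=O)c(OC(C)=O)c1)[C@H]2c1cc(OC(C)=O)cc(OC(C)=O)c1
F9 | step 17 | octaacetate of 26 | CC(=O)Oc1ccc(/C=C/c2cc(OC(C)=O)c3c(c2)O[C@@H](c2ccc(OC(C)=O)cc2)[C@@H]3c2cc(OC(C)=O)c3c(c2)O[C@H](c2ccc(OC(C)=O)c(OC(C)=O)c2)[C@H]3c2cc(OC(C)=O)cc(OC(C)=O)c2)cc1
A1 | alternative 1 | (3S,4S)-7-bromo-3-(3,4-dimethoxyphenyl)-4-(3,5-dimethoxyphenyl)-5-methoxychroman-2-one | O=C1Oc2cc(Br)cc(OC)c2[C@H](c2cc(OC)cc(OC)c2)[C@H]1c1ccc(OC)c(OC)c1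
A2 | alternative 2 | hesperetin, (2S)-5,7-dihydroxy-2-(3-hydroxy-4-methoxyphenyl)chroman-4-one | COc1ccc(cc1O)[C@@H]1CC(=O)c2c(O)cc(O)cc2O1
A3 | alternative 2 | methyl (2S,3S)-6-benzyloxy-2-(3,4-dimethoxyphenyl)-4-methoxy-2,3-dihydrobenzofuran-3-carboxylate | c1ccccc1COc1cc(OC)c2c(c1)O[C@H](c1ccc(OC)c(OC)c1)[C@H]2C(=O)OC
A4 | alternative 3 | (2S,3S)-6-[(2R,3R)-6-bromo-4-methoxy-2-(4-methoxyphenyl)-2,3-dihydrobenzofuran-3-yl]-2-(3,4-dimethoxyphenyl)-3-(3,5-dimethoxyphenyl)-3,5,6,7-tetrahydrobenzofuran-4(2H)-one (either configuration at C6) | Brc1cc(OC)c2c(c1)O[C@@H](c1ccc(OC)cc1)[C@@H]2C1CC(=O)C2=C(C1)O[C@H](c1ccc(OC)c(OC)c1)[C@H]2c1cc(OC)cc(OC)c1
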